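**Strategy**

The cyclopentane ring is opened at C1–C2 and C3–C4 (daucane numbering, given below), excising a two-carbon acrylate unit. The precursor is a monocyclic trans-disubstituted cycloheptene carrying an isobutyryl group on C5 and an exocyclic methylene on C1, i.e. the angular methyl in latent form. In one operation, iron-hydride hydrogen-atom transfer makes the tertiary C1 radical, Giese addition to methyl acrylate forms C1–C2, and the derived iron enolate adds to the C4 ketone to form C3–C4. The step exploits the 1,3-relationship of quaternary C1 and carbinol C4 across ring-fusion carbon C5 of the five-membered ring; C5 relays its configuration to both. The ester is excised afterwards.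

Key step: step 7

Remark on numbering: C1 = methyl-bearing ring-fusion carbon, C2 and C3 = ring CH2 groups, C4 = isopropyl-bearing carbinol carbon, C5 = ring-fusion CH, C6 = secondary carbinol, C7 = CH2, C8 = methyl-bearing carbon, C9 = CH, C10 = CH2. The angular methyl is β and H-5 is α.

Remark (assumption): the (–)-menthone-derived dialkylbromoborane of step 4 is taken to deliver the (4S,5S)-anti aldol; if its sense is the opposite, the reagent from (+)-menthone is used.

**Route**

Step 1
Reactants: 1 3-chloro-2-(chloromethyl)prop-1-ene (3 equiv); 2 vinylmagnesium bromide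
Product: 3 2-(chloromethyl)penta-1,4-diene
Conditions: CuI (5 mol %), THF, –30 to 0 °C
Reagents that add atoms: none
Why: Copper-catalysed allylic substitution of a symmetric bis-allylic dichloride, in which SN2 and SN2′ attack give the same skipped diene; the excess of 1 should limit double vinylation.

Step 2
Reactants: 3 2-(chloromethyl)penta-1,4-diene; 4 2-methylpropanenitrile
Product: 7 2-methyl-5-methylideneoct-7-en-3-one, via allylzinc chloride 5 (not isolated), via N-zincio ketimine 6 (not isolated)
Conditions: Zn dust, LiCl, THF, 0 °C to rt; then 4, rt; then 1 M aq. HCl, 0 °C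
Reagents that add atoms: water, O
Why: LiCl-assisted zinc insertion and Blaise-type addition of the 2-substituted allylzinc to the nitrile (allylic transposition is degenerate), then mild hydrolysis of the ketimine, should give the β,γ-unsaturated ketone without conjugation.

Step 3
Reactants: 8 3-methylbut-3-en-1-ol
Product: 9 3-methylbut-3-enal
Conditions: Dess–Martin periodinane, CH2Cl2, 0 °C; used at once as a cold solution
Reagents that add atoms: none
Why: Dess–Martin oxidation under neutral conditions should give the β,γ-unsaturated aldehyde without migration of the double bond.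

Step 4
Reactants: 7 2-methyl-5-methylideneoct-7-en-3-one; 9 3-methylbut-3-enal
Product: 11 (4S,5S)-5-hydroxy-2,7-dimethyl-4-(penta-1,4-dien-2-yl)oct-7-en-3-one, via E-enol borinate 10 (not isolated)
Conditions: bis[(2-isopropyl-5-methylcyclohexyl)methyl]bromoborane from (–)-menthone, Et3N, CH2Cl2/Et2O, –78 °C; then 9, –78 °C; then MeOH, pH 7 buffer, H2O2, 0 °C
Reagents that add atoms: none
Why: Regioselective enolisation on the methylene side gives the E-enol borinate, whose chair (Zimmerman–Traxler) boron aldol should give the anti adduct, with the menthone-derived ligands selecting the aldehyde face (enantioselective anti boron aldol of a ketone).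

Step 5
Reactants: 11 (4S,5S)-5-hydroxy-2,7-dimethyl-4-(penta-1,4-dien-2-yl)oct-7-en-3-one
Product: 12 (4S,5S)-2,7-dimethyl-4-(penta-1,4-dien-2-yl)-5-{[tri(propan-2-yl)silyl]oxy}oct-7-en-3-one
Conditions: TIPSOTf, 2,6-lutidine, CH2Cl2, –78 to 0 °C
Reagents that add atoms: triisopropylsilyl triflate, CC(C)[Si](C(C)C)(C(C)C)OS(=O)(=O)C(F)(F)F
Why: Silylation under non-enolising conditions should leave the acidic C5–H untouched; the bulky TIPS group is chosen because it should not migrate to the tertiary alkoxide formed in step 12.

Step 6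
Reactants: 12 (4S,5S)-2,7-dimethyl-4-(penta-1,4-dien-2-yl)-5-{[tri(propan-2-yl)silyl]oxy}oct-7-en-3-one
Product: 13 2-methyl-1-[(1S,2S)-4-methyl-7-methylidene-2-{[tri(propan-2-yl)silyl]oxy}cyclohept-4-en-1-yl]propan-1-one
Conditions: second-generation Hoveyda–Grubbs catalyst (5 mol %), CH2Cl2 (2 mM), 40 °C
Reagents that add atoms: none
Why: Ring-closing metathesis between the allyl and methallyl termini should form the trisubstituted C8=C9 cycloheptene; the exocyclic methylene cannot give a reasonable ring and should stay untouched.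

Step 7
Reactants: 13 2-methyl-1-[(1S,2S)-4-methyl-7-methylidene-2-{[tri(propan-2-yl)silyl]oxy}cyclohept-4-en-1-yl]propan-1-one; 14 methyl acrylate (3 equiv)
Product: 17 methyl 4β-hydroxy-6α-{[tri(propan-2-yl)silyl]oxy}dauc-8-ene-3-carboxylate (trans-fused; mixture of C3 epimers), via tertiary C1 radical 15 (not isolated), via iron ester enolate 16 (not isolated)
Conditions: Fe(acac)3 (30 mol %), PhSiH3 (2.5 equiv), EtOH/THF, 50 °C
Reagents that add atoms: none
Why: Fe(acac)3 and PhSiH3 generate a trivalent iron hydride that transfers a hydrogen atom to the exocyclic CH2 of 13 (Markovnikov), the tertiary C1 radical 15 adds to the β-carbon of methyl acrylate (C1–C2), and the α-ester radical is reduced by divalent iron to the iron enolate 16, which adds to the C4 ketone (C3–C4) before it is protonated. The closest known reaction type is the HAT-initiated Giese addition/aldol sequence (radical–polar crossover annulation of an alkenyl ketone with an unsaturated carbonyl acceptor). The cyclopentane closes by a 5-(enolexo)-exo-trig aldol of a C2–C3 chain that sits trans to the acyl group on the cycloheptene, which gives the trans ring fusion. C1 is controlled by the C5 stereocentre: the acrylate should approach the planar radical on the face anti to the adjacent isobutyryl group, so that C2 lies cis to H-5 and the new methyl (the former methylene) cis to C4. C4 is set in the ring closure with the isopropyl group cis to H-5, away from the C5–C6 bond and the angular methyl, which places the oxygen β. The step needs hydrogen-atom transfer to the 1,1-disubstituted alkene in preference to the trisubstituted C8=C9 alkene (secured by the lower steric demand of the methylene, as in isopropenyl-selective reactions of limonene) and ring closure faster than enolate protonation (secured by intramolecularity).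

Step 8
Reactants: 17 methyl 4β-hydroxy-6α-{[tri(propan-2-yl)silyl]oxy}dauc-8-ene-3-carboxylate
Product: 18 4β-hydroxy-6α-{[tri(propan-2-yl)silyl]oxy}dauc-8-ene-3-carboxylic acid
Conditions: LiOH·H2O, THF/MeOH/H2O, 40 °C; then 1 M HCl to pH 3
Reagents that add atoms: lithium hydroxide, [Li+].[OH-]
Why: Saponification of the methyl ester; the silyl ether and the tertiary alcohol should survive, and retro-aldol of a β-hydroxy ester should be slow under these conditions.

Step 9
Reactants: 18 4β-hydroxy-6α-{[tri(propan-2-yl)silyl]oxy}dauc-8-ene-3-carboxylic acid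
Product: 20 6α-{[tri(propan-2-yl)silyl]oxy}dauc-8-en-4β-ol, via Barton ester 19 (not isolated)
Conditions: 1-hydroxypyridine-2(1H)-thione, EDC·HCl, DMAP (cat.), CH2Cl2, 0 °C to rt, dark; then t-BuSH, visible light, rt
Reagents that add atoms: none
Why: Barton reductive decarboxylation removes the activating group; the secondary C3 radical takes a hydrogen atom from the thiol, and C3 is no longer a stereocentre.

Step 10
Reactants: 21 4-hydroxy-3-methoxybenzoic acid (vanillic acid)
Product: 22 tert-butyldimethylsilyl 4-[(tert-butyldimethylsilyl)oxy]-3-methoxybenzoate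
Conditions: TBSCl (2.2 equiv), imidazole, DMF, rt
Reagents that add atoms: tert-butyldimethylsilyl chloride, CC(C)(C)[Si](C)(C)Cl
Why: Silylation of the phenol and the acid in one pot masks the phenol for the acylation.

Step 11
Reactants: 22 tert-butyldimethylsilyl 4-[(tert-butyldimethylsilyl)oxy]-3-methoxybenzoate
Product: 23 4-[(tert-butyldimethylsilyl)oxy]-3-methoxybenzoyl chloride
Conditions: (COCl)2, DMF (cat.), CH2Cl2, 0 °C to rt
Reagents that add atoms: oxalyl chloride, ClC(=O)C(=O)Cl
Why: Vilsmeier-type activation converts a silyl ester directly into the acid chloride under neutral conditions that should leave the aryl silyl ether intact.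

Step 12
Reactants: 20 6α-{[tri(propan-2-yl)silyl]oxy}dauc-8-en-4β-ol; 23 4-[(tert-butyldimethylsilyl)oxy]-3-methoxybenzoyl chloride
Product: 25 6α-{[tri(propan-2-yl)silyl]oxy}dauc-8-en-4β-yl 4-[(tert-butyldimethylsilyl)oxy]-3-methoxybenzoate, via lithium alkoxide 24 (not isolated)
Conditions: n-BuLi, THF, –78 °C; then 23, –78 to 0 °C
Reagents that add atoms: none
Why: O-Acylation of a lithium tertiary alkoxide with an aroyl chloride (as in the preparation of tert-butyl benzoates); C4 keeps its configuration because the C–O bond is not touched.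

Step 13
Reactants: 25 6α-{[tri(propan-2-yl)silyl]oxy}dauc-8-en-4β-yl 4-[(tert-butyldimethylsilyl)oxy]-3-methoxybenzoate
Product: 26 6α-hydroxydauc-8-en-4β-yl 4-hydroxy-3-methoxybenzoate
Conditions: HF·pyridine, pyridine, THF, 0 °C to rt
Reagents that add atoms: none
Why: Fluoride-mediated cleavage of both silyl ethers under mildly acidic, non-basic conditions, so that no C6 alkoxide is formed and the tertiary ester should not migrate to O-6.

Step 14
Reactants: 26 6α-hydroxydauc-8-en-4β-yl 4-hydroxy-3-methoxybenzoate
Product: 27 8α,9α-epoxy-6α-hydroxydaucan-4β-yl 4-hydroxy-3-methoxybenzoate (target)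
Conditions: VO(acac)2 (5 mol %), t-BuOOH (1.5 equiv), CH2Cl2, 0 °C to rt
Reagents that add atoms: tert-butyl hydroperoxide, CC(C)(C)OO
Why: Hydroxyl-directed epoxidation: the vanadium alkoxide of the homoallylic 6α-OH should deliver oxygen to the α-face of C8=C9, the β-face being shielded as well by the angular methyl; the electron-poor vanillate phenol should tolerate the short, cold reaction.

**Compound list**

1 | 3-chloro-2-(chloromethyl)prop-1-ene | C=C(CCl)CCl | starting material
2 | vinylmagnesium bromide | C=C[Mg]Br | starting material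
3 | 2-(chloromethyl)penta-1,4-diene | C=CCC(=C)CCl | intermediate
4 | 2-methylpropanenitrile | CC(C)C#N | starting material
5 | (2-methylidenepent-4-en-1-yl)zinc chloride | C=CCC(=C)C[Zn]Cl | intermediate (not isolated)
6 | N-chlorozincio ketimine of 7 | CC(C)C(=N[Zn]Cl)CC(=C)CC=C | intermediate (not isolated)
7 | 2-methyl-5-methylideneoct-7-en-3-one | CC(C)C(=O)CC(=C)CC=C | intermediate
8 | 3-methylbut-3-en-1-ol | C=C(C)CCO | starting material
9 | 3-methylbut-3-enal | C=C(C)CC=O | intermediate
10 | E-enol borinate of 7 with the menthone-derived dialkylboryl group | CC(C)[C@@H]1CC[C@@H](C)C[C@H]1CB(C[C@@H]1C[C@H](C)CC[C@H]1C(C)C)O/C(C(C)C)=C/C(=C)CC=C | intermediate (not isolated)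
11 | (4S,5S)-5-hydroxy-2,7-dimethyl-4-(penta-1,4-dien-2-yl)oct-7-en-3-one (anti aldol) | C=CCC(=C)[C@H](C(=O)C(C)C)[C@@H](O)CC(C)=C | intermediate
12 | (4S,5S)-2,7-dimethyl-4-(penta-1,4-dien-2-yl)-5-{[tri(propan-2-yl)silyl]oxy}oct-7-en-3-one | C=CCC(=C)[C@H](C(=O)C(C)C)[C@@H](O[Si](C(C)C)(C(C)C)C(C)C)CC(C)=C | intermediate
13 | 2-methyl-1-[(1S,2S)-4-methyl-7-methylidene-2-{[tri(propan-2-yl)silyl]oxy}cyclohept-4-en-1-yl]propan-1-one (acyl and silyloxy trans) | C=C1CC=C(C)C[C@H](O[Si](C(C)C)(C(C)C)C(C)C)[C@H]1C(=O)C(C)C | intermediate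
14 | methyl acrylate | C=CC(=O)OC | starting material
15 | tertiary C1 radical from 13 (methylene converted to methyl) | C[C]1CC=C(C)C[C@H](O[Si](C(C)C)(C(C)C)C(C)C)[C@H]1C(=O)C(C)C | intermediate (not isolated)
16 | iron-bound ester enolate of the Giese adduct (drawn as the enolate anion; C2 trans to the acyl group) | COC([O-])=CC[C@]1(C)CC=C(C)C[C@H](O[Si](C(C)C)(C(C)C)C(C)C)[C@H]1C(=O)C(C)C | intermediate (not isolated)
17 | methyl 4β-hydroxy-6α-{[tri(propan-2-yl)silyl]oxy}dauc-8-ene-3-carboxylate (1β-methyl, 5α-H, trans-fused; C3 epimers) | O[C@@]1(C(C)C)C(C(=O)OC)C[C@]2(C)CC=C(C)C[C@H](O[Si](C(C)C)(C(C)C)C(C)C)[C@H]21 | intermediate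
18 | 4β-hydroxy-6α-{[tri(propan-2-yl)silyl]oxy}dauc-8-ene-3-carboxylic acid (C3 epimers) | O[C@@]1(C(C)C)C(C(=O)O)C[C@]2(C)CC=C(C)C[C@H](O[Si](C(C)C)(C(C)C)C(C)C)[C@H]21 | intermediate
19 | 2-thioxopyridin-1(2H)-yl ester of 18 (Barton ester) | O[C@@]1(C(C)C)C(C(=O)ON3C=CC=CC3=S)C[C@]2(C)CC=C(C)C[C@H](O[Si](C(C)C)(C(C)C)C(C)C)[C@H]21 | intermediate (not isolated)
20 | 6α-{[tri(propan-2-yl)silyl]oxy}dauc-8-en-4β-ol (1β-methyl, 5α-H, trans-fused) | O[C@@]1(C(C)C)CC[C@]2(C)CC=C(C)C[C@H](O[Si](C(C)C)(C(C)C)C(C)C)[C@H]21 | intermediate
21 | 4-hydroxy-3-methoxybenzoic acid | COc1cc(C(=O)O)ccc1O | starting material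
22 | tert-butyldimethylsilyl 4-[(tert-butyldimethylsilyl)oxy]-3-methoxybenzoate | COc1cc(C(=O)O[Si](C)(C)C(C)(C)C)ccc1O[Si](C)(C)C(C)(C)C | intermediate
23 | 4-[(tert-butyldimethylsilyl)oxy]-3-methoxybenzoyl chloride | COc1cc(C(Cl)=O)ccc1O[Si](C)(C)C(C)(C)C | intermediate
24 | lithium 4β-alkoxide of 20 | [Li]O[C@@]1(C(C)C)CC[C@]2(C)CC=C(C)C[C@H](O[Si](C(C)C)(C(C)C)C(C)C)[C@H]21 | intermediate (not isolated)
25 | 6α-{[tri(propan-2-yl)silyl]oxy}dauc-8-en-4β-yl 4-[(tert-butyldimethylsilyl)oxy]-3-methoxybenzoate | COc1cc(C(=O)O[C@@]2(C(C)C)CC[C@]3(C)CC=C(C)C[C@H](O[Si](C(C)C)(C(C)C)C(C)C)[C@H]32)ccc1O[Si](C)(C)C(C)(C)C | intermediate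
26 | 6α-hydroxydauc-8-en-4β-yl 4-hydroxy-3-methoxybenzoate | COc1cc(C(=O)O[C@@]2(C(C)C)CC[C@]3(C)CC=C(C)C[C@H](O)[C@H]32)ccc1O | intermediate
27 | 8α,9α-epoxy-6α-hydroxydaucan-4β-yl 4-hydroxy-3-methoxybenzoate | COc1cc(C(=O)O[C@@]2(C(C)C)CC[C@]3(C)C[C@@H]4O[C@]4(C)C[C@H](O)[C@H]32)ccc1O | target

**Step count and risks**

Total step count: 14. Longest linear sequence: 11 steps (1, 2, 4, 5, 6, 7, 8, 9, 12, 13, 14).

Steps most likely to fail:

Step 7. The iron enolate may be protonated by the alcohol before it closes onto the hindered isopropyl ketone, and the radical addition may show only moderate facial selectivity. The fallback sets out from compound 13 and makes the two bonds in sequence. The same hydrogen-atom-transfer conditions with methyl 2-chloroacrylate should give methyl 2-chloro-3-[1,5-dimethyl-2-(2-methylpropanoyl)-3-{[tri(propan-2-yl)silyl]oxy}cyclohept-5-en-1-yl]propanoate F1. SmI2 in THF at –78 °C should then generate the samarium enolate regiospecifically at C3 (divalent samarium reduces the C–Cl bond) and close the ring by an intramolecular Reformatsky reaction. The route is rejoined at compound 17.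

Step 12. Acylation of the hindered tertiary alkoxide may stall, or the alkoxide may be consumed by side reactions before it is acylated. The fallback sets out from compound 20 and builds the ester by carbonylation instead of acyl transfer. The sodium alkoxide of 20 (NaH) would be coupled with tert-butyl(4-iodo-2-methoxyphenoxy)dimethylsilane F2 under CO (1 atm) with Pd(OAc)2 and Xantphos in toluene at 80 °C (palladium-catalysed alkoxycarbonylation of an aryl iodide). The route is rejoined at compound 25.

Step 4. The chiral boron aldol may give insufficient enantio- or anti-selectivity, or the β,γ-unsaturated ketone may epimerise or conjugate during enolisation. The fallback sets out from compound 7 and uses an achiral anti aldol followed by resolution. Dicyclohexylboron chloride and Et3N with 9 should give the racemic anti aldol, i.e. 11 together with its enantiomer (4R,5R)-5-hydroxy-2,7-dimethyl-4-(penta-1,4-dien-2-yl)oct-7-en-3-one F3. Candida antarctica lipase B with vinyl acetate is expected, by the usual empirical rule for secondary alcohols, to acetylate the (5R)-alcohol to (4R,5R)-2,7-dimethyl-3-oxo-4-(penta-1,4-dien-2-yl)oct-7-en-5-yl acetate F4 and leave 11 untouched. After chromatographic separation the route is rejoined at compound 11.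

Further compounds
F1 | step 7 | methyl 2-chloro-3-[1,5-dimethyl-2-(2-methylpropanoyl)-3-{[tri(propan-2-yl)silyl]oxy}cyclohept-5-en-1-yl]propanoate (ring configured as in 17; epimers at the chlorinated carbon) | COC(=O)C(Cl)C[C@]1(C)CC=C(C)C[C@H](O[Si](C(C)C)(C(C)C)C(C)C)[C@H]1C(=O)C(C)C
F2 | step 12 | tert-butyl(4-iodo-2-methoxyphenoxy)dimethylsilane | COc1cc(I)ccc1O[Si](C)(C)C(C)(C)C
F3 | step 4 | (4R,5R)-5-hydroxy-2,7-dimethyl-4-(penta-1,4-dien-2-yl)oct-7-en-3-one | C=CCC(=C)[C@@H](C(=O)C(C)C)[C@H](O)CC(C)=C
F4 | step 4 | (4R,5R)-2,7-dimethyl-3-oxo-4-(penta-1,4-dien-2-yl)oct-7-en-5-yl acetate | C=CCC(=C)[C@@H](C(=O)C(C)C)[C@H](OC(C)=O)CC(C)=C
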